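Over 20 h the substrate in this flask can go to target, side product or homo dimer, and the way to target starts shut, with none of the gas dissolved at the start.

    gas phase ⇌ dissolved gas, rate k1*(csat - [dissolved gas]) (k1 = 1.3 /h, csat = 26 mM)
    substrate + dissolved gas ⇌ target (K2 = 1200 /M, k2 = 9.4 /M/h)
    substrate → side product (k3 = 0.14 /h)
    2 substrate → homo dimer (k4 = 2.5 /M/h)

substrate 0.10 M; gas phase 26 mM (held); time 20 h

- a species is counted by the substrate in it: one homo dimer counts as two
- a step written with two of one species runs at k times the square of its concentration and takes two of it each time
- at the start none of the gas is dissolved
- run time (flask): 20 h

* amount of target at 20 h, in percent of the substrate charged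
* the change that raises the amount of target at 20 h, in percent of the substrate charged most ("none" if none brings more than 2 percentage points) (cedar / ash / none)
* amount of target at 20 h, in percent of the substrate charged, after ash

I reckoned in rates per unit of substrate. At the start the homo dimer path ran at 0.500 /h and the side product path at 0.14 /h, with capture at zero. I took the gas to arrive after about 0.769 h, one over the transfer coefficient, which is shorter than the 2.00 h of the dimer path, so I counted no capture before then and a saturated solution after it. That makes capture pseudo-first-order at 0.244 /h. During the wait the dimer rate fell by a factor 0.658, to 0.329 /h. It slowed further as capture and side product together ran at 0.384 /h. Summing that slowing gave 30.2 %: the capture yield, which is capture rate over starting dimer rate, times the natural logarithm of one plus the dimer rate at arrival over those two steady rates. Doubling saturation, which is ash, gave 41.1 %. Halving the wait, as cedar does in my reckoning by doubling the transfer coefficient, gave 34.8 %. I committed to ash.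

The forecast gave 28 %, and 42 % after ash, the change it put first on the ground that “faster transfer can only bring the gas closer to the existing ceiling”. My first figure stood above its own, my second below.

The simulated flask gave 27.4 %, and 40.0 % after ash. Ash brought 13 percentage points and cedar 3.9 points, so the forecast held.

My capture yield stood 2.8 points above the flask, and it is reckoned with no way back from target. The flask had not come to rest at 20.0 h, with substrate down to 0.579 %. Run to 200 h, its target fell from 27.4 % to 16.4 % while side product rose from 28.1 % to 39.1 %, and homo dimer stood at 44.2 %.

In the neighbour charged with 0.025 M of substrate, the dimer rate starts at 0.125 /h, and the capture yield gives 46.4 %. That flask gave 43.6 %.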